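**Retrosynthetic overview** (eudesmane numbering: ring A = C1–C5 + C10, ring B = C5–C10; C4 carbinol, C6 ester carbon, C7 isopropyl carbon, C10 quaternary)
1. Target 19 ⇒ Horner–Wadsworth–Emmons olefination with isovanillin 18 and acylation with phosphonoacetic acid 16 ⇒ eudesmane-4β,6β-diol 15.
2. 15 ⇒ bicyclic enone 11 (C4=O, C5=C6): C4 by methyllithium addition, C5/C6 by hydroboration of C5=C6, C6 inverted by oxidation/reduction; every reagent enters anti to the axial C10 methyl group.
3. 11 ⇒ ring B cut at C9–C10 and C5–C6: 3-methylcyclohex-2-enone 6 (ring A, bought) + Grignard reagent 7 (C6–C9 with the C7 centre, C6 as acetal). One pot: asymmetric conjugate addition at the quaternary carbon, then Mukaiyama aldol/elimination.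
4. Enabling feature: O–C4 and O–C6 stand 1,3 across the fusion carbon C5 and the quaternary C10 is β to C4. With C4 as a ketone, C5=C10 of ring A is an enone whose β-carbon (C10) and α-carbon (C5) are exactly the two ring-B atoms that must be bonded to C9 and C6.
5. Ring order: ring A present from the start, ring B closed last (step 4); C7 comes from asymmetric isopropyl conjugate addition to enoate 1 (steps 1–3).

Key step: step 4

Remark: enoate 1 is taken as a catalogue compound (otherwise one Wittig step from aqueous dimethoxyacetaldehyde); the antipode of each chiral ligand is chosen to give the stated configuration.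

**Step 1**
Reactants: 1 methyl (2E)-4,4-dimethoxybut-2-enoate; 2 isopropylmagnesium bromide
Product: 3 methyl (3S)-3-(dimethoxymethyl)-4-methylpentanoate
Conditions: CuI (cat.), Tol-BINAP (cat.), t-BuOMe, −40 °C; then H2O
Reagents that add atoms: none
Why: Copper-catalysed asymmetric conjugate addition of a Grignard reagent to an (E)-enoate; the chiral bisphosphine–copper complex selects one face of the β-carbon and sets C7 as S, and the γ-acetal cannot eliminate from the ester enolate.

**Step 2**
Reactants: 3 methyl (3S)-3-(dimethoxymethyl)-4-methylpentanoate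
Product: 4 (3S)-3-(dimethoxymethyl)-4-methylpentan-1-ol
Conditions: LiAlH4, THF, 0 °C; NaOH/H2O work-up
Reagents that add atoms: none
Why: Hydride reduction of the ester to the primary alcohol; the acetal survives and C7, which is not α to the carbonyl group, cannot epimerise.

**Step 3**
Reactants: 4 (3S)-3-(dimethoxymethyl)-4-methylpentan-1-ol
Product: 5 (3S)-1-bromo-3-(dimethoxymethyl)-4-methylpentane
Conditions: CBr4, PPh3, imidazole, CH2Cl2, 0 °C
Reagents that add atoms: carbon tetrabromide, BrC(Br)(Br)Br
Why: Appel bromination (SN2 at the primary carbon) under buffered conditions that spare the dimethyl acetal.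

**Step 4**
Reactants: 5 (3S)-1-bromo-3-(dimethoxymethyl)-4-methylpentane; 6 3-methylcyclohex-2-en-1-one
Product: 11 (4aR,7S)-4a-methyl-7-(propan-2-yl)-3,4,4a,5,6,7-hexahydronaphthalen-1(2H)-one, via Grignard reagent 7 (not isolated), via magnesium enolate 8 (not isolated), via silyl enol ether 9 (not isolated), via methoxy ketone 10 (not isolated)
Conditions: Mg, Et2O; then 6, Cu(OTf)2 (3 mol%), chiral N-mesityl hydroxyalkyl imidazolinium salt (4 mol%), Et2O, −30 °C; then CH2Cl2, TMSOTf, −78 to −40 °C; then DBU, to 23 °C
Reagents that add atoms: none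
Why: The alkyl–copper species formed from 7, steered by its chiral carbene ligand, delivers the C6–C9 chain 1,4 to C10 of 6 and gives the regio-defined C4–C5 enolate 8; TMSOTf silylates it on oxygen (9) and then ionises the dimethyl acetal to a C6 oxocarbenium ion that C5 attacks, and DBU expels methanol from 10 by E1cB. The closest known reactions are the copper-catalysed asymmetric conjugate addition of Grignard reagents to 3-methylcyclohex-2-enone, which builds all-carbon quaternary centres, and the TMSOTf-mediated Mukaiyama aldol of silyl enol ethers with dimethyl acetals. Ring B is closed through C5–C6 in a 6-(enolexo)-exo-trig mode after the C9–C10 bond has joined the two fragments at the quaternary carbon. C10 (R) is set by the catalyst, which picks one enantiotopic face of the enone, while C7 stays as made because it is never next to a free carbonyl group and the acetal is ionised without base; the C5 and C6 centres of 10 are transient and vanish on elimination. The step needs 1,4- over 1,2-addition (copper catalysis), an enolate fixed towards C5 (it is formed there and trapped on oxygen before proton transfer) and closure of a six-membered ring only (C5 is the sole nucleophilic carbon). Because 5 is already enantioenriched, the minor C10 epimer would be a diastereomer of 11 and should be removable by chromatography.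

**Step 5**
Reactants: 11 (4aR,7S)-4a-methyl-7-(propan-2-yl)-3,4,4a,5,6,7-hexahydronaphthalen-1(2H)-one
Product: 12 (1S,4aR,7S)-1,4a-dimethyl-7-(propan-2-yl)-1,2,3,4,4a,5,6,7-octahydronaphthalen-1-ol
Conditions: MeLi, Et2O, −78 °C; then H2O
Reagents that add atoms: methyllithium, [Li]C
Why: 1,2-Addition of methyllithium to the enone carbonyl; the C10 methyl group is axial on ring A and 1,3 to C4, so the reagent should enter from the opposite (α) face and give the 4β-hydroxy-4α-methyl carbinol (4S).

**Step 6**
Reactants: 12 (1S,4aR,7S)-1,4a-dimethyl-7-(propan-2-yl)-1,2,3,4,4a,5,6,7-octahydronaphthalen-1-ol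
Product: 13 (1S,2S,4aR,8S,8aS)-4a,8-dimethyl-2-(propan-2-yl)decahydronaphthalene-1,8-diol
Conditions: BH3·THF (excess), THF, 0 to 23 °C; then NaOH, H2O2
Reagents that add atoms: hydrogen peroxide, OO
Why: Hydroboration–oxidation of the trisubstituted C5=C6 alkene puts boron on C6 and adds syn on the α face, away from the axial C10 methyl and C4 hydroxyl groups, which should set 5α-H (trans ring fusion) and 6α-OH as in the hydroboration of steroidal 5-enes.

**Step 7**
Reactants: 13 (1S,2S,4aR,8S,8aS)-4a,8-dimethyl-2-(propan-2-yl)decahydronaphthalene-1,8-diol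
Product: 14 (2S,4aR,8S,8aR)-8-hydroxy-4a,8-dimethyl-2-(propan-2-yl)octahydronaphthalen-1(2H)-one
Conditions: Dess–Martin periodinane, pyridine, CH2Cl2, 0 to 23 °C
Reagents that add atoms: none
Why: Dess–Martin oxidation of the secondary C6 alcohol; the tertiary C4 alcohol cannot be oxidised and the buffered neutral medium should avoid retro-aldol cleavage, dehydration and epimerisation at C5 or C7.

**Step 8**
Reactants: 14 (2S,4aR,8S,8aR)-8-hydroxy-4a,8-dimethyl-2-(propan-2-yl)octahydronaphthalen-1(2H)-one
Product: 15 (1R,2S,4aR,8S,8aS)-4a,8-dimethyl-2-(propan-2-yl)decahydronaphthalene-1,8-diol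
Conditions: NaBH4, MeOH, 0 °C
Reagents that add atoms: none
Why: Borohydride reduction of the C6 ketone; the β face is blocked by the syn-axial C10 methyl and C4 hydroxyl groups, so equatorial (α-face) attack should give the axial 6β-alcohol (6R), as known for 6-oxo-5α-steroids.

**Step 9**
Reactants: 15 (1R,2S,4aR,8S,8aS)-4a,8-dimethyl-2-(propan-2-yl)decahydronaphthalene-1,8-diol; 16 (diethoxyphosphoryl)acetic acid
Product: 17 (1R,2S,4aR,8S,8aS)-8-hydroxy-4a,8-dimethyl-2-(propan-2-yl)decahydronaphthalen-1-yl 2-(diethoxyphosphoryl)acetate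
Conditions: DCC, DMAP (cat.), CH2Cl2, 23 °C
Reagents that add atoms: none
Why: Steglich esterification of the only acylable hydroxyl group, the secondary 6β-OH, with a small acid that is activated in a ketene-like form; the tertiary C4 alcohol is inert.

**Step 10**
Reactants: 17 (1R,2S,4aR,8S,8aS)-8-hydroxy-4a,8-dimethyl-2-(propan-2-yl)decahydronaphthalen-1-yl 2-(diethoxyphosphoryl)acetate; 18 3-hydroxy-4-methoxybenzaldehyde (isovanillin)
Product: 19 (1R,2S,4aR,8S,8aS)-8-hydroxy-4a,8-dimethyl-2-(propan-2-yl)decahydronaphthalen-1-yl (2E)-3-(3-hydroxy-4-methoxyphenyl)prop-2-enoate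
Conditions: LiCl, DBU (excess), MeCN, 23 °C; aq. NH4Cl
Reagents that add atoms: none
Why: Horner–Wadsworth–Emmons olefination under Masamune–Roush conditions tolerates the free phenol (meta to the aldehyde) and the hindered ester and should give the (E)-cinnamate, so no protecting group is needed.

**Compound list**
1 | methyl (2E)-4,4-dimethoxybut-2-enoate | COC(=O)/C=C/C(OC)OC | starting material
2 | isopropylmagnesium bromide | CC(C)[Mg]Br | starting material
3 | methyl (3S)-3-(dimethoxymethyl)-4-methylpentanoate | COC(=O)C[C@H](C(OC)OC)C(C)C | intermediate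
4 | (3S)-3-(dimethoxymethyl)-4-methylpentan-1-ol | OCC[C@H](C(OC)OC)C(C)C | intermediate
5 | (3S)-1-bromo-3-(dimethoxymethyl)-4-methylpentane | BrCC[C@H](C(OC)OC)C(C)C | intermediate
6 | 3-methylcyclohex-2-en-1-one | CC1=CC(=O)CCC1 | starting material
7 | [(3S)-3-(dimethoxymethyl)-4-methylpentyl]magnesium bromide | Br[Mg]CC[C@H](C(OC)OC)C(C)C | intermediate
8 | bromomagnesium (3R)-3-[(3S)-3-(dimethoxymethyl)-4-methylpentyl]-3-methylcyclohex-1-en-1-olate | C[C@]1(CC[C@H](C(OC)OC)C(C)C)CCCC(O[Mg]Br)=C1 | intermediate
9 | trimethyl({(3R)-3-[(3S)-3-(dimethoxymethyl)-4-methylpentyl]-3-methylcyclohex-1-en-1-yl}oxy)silane | C[Si](C)(C)OC1=C[C@@](C)(CC[C@H](C(OC)OC)C(C)C)CCC1 | intermediate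
10 | (4aR,7S)-8-methoxy-4a-methyl-7-(propan-2-yl)octahydronaphthalen-1(2H)-one (epimers at C8 and C8a) | COC1C2[C@](C)(CCCC2=O)CC[C@H]1C(C)C | intermediate
11 | (4aR,7S)-4a-methyl-7-(propan-2-yl)-3,4,4a,5,6,7-hexahydronaphthalen-1(2H)-one | C1=C2[C@](C)(CCCC2=O)CC[C@H]1C(C)C | intermediate
12 | (1S,4aR,7S)-1,4a-dimethyl-7-(propan-2-yl)-1,2,3,4,4a,5,6,7-octahydronaphthalen-1-ol | C1=C2[C@](C)(CCC[C@]2(C)O)CC[C@H]1C(C)C | intermediate
13 | (1S,2S,4aR,8S,8aS)-4a,8-dimethyl-2-(propan-2-yl)decahydronaphthalene-1,8-diol (4β,6α-diol) | O[C@@H]1[C@@H]2[C@](C)(CCC[C@]2(C)O)CC[C@H]1C(C)C | intermediate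
14 | (2S,4aR,8S,8aR)-8-hydroxy-4a,8-dimethyl-2-(propan-2-yl)octahydronaphthalen-1(2H)-one | O=C1[C@@H]2[C@](C)(CCC[C@]2(C)O)CC[C@H]1C(C)C | intermediate
15 | (1R,2S,4aR,8S,8aS)-4a,8-dimethyl-2-(propan-2-yl)decahydronaphthalene-1,8-diol (4β,6β-diol) | O[C@H]1[C@@H]2[C@](C)(CCC[C@]2(C)O)CC[C@H]1C(C)C | intermediate
16 | (diethoxyphosphoryl)acetic acid | CCOP(=O)(OCC)CC(=O)O | starting material
17 | (1R,2S,4aR,8S,8aS)-8-hydroxy-4a,8-dimethyl-2-(propan-2-yl)decahydronaphthalen-1-yl 2-(diethoxyphosphoryl)acetate | CCOP(=O)(OCC)CC(=O)O[C@H]1[C@@H]2[C@](C)(CCC[C@]2(C)O)CC[C@H]1C(C)C | intermediate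
18 | 3-hydroxy-4-methoxybenzaldehyde | COc1ccc(C=O)cc1O | starting material
19 | (1R,2S,4aR,8S,8aS)-8-hydroxy-4a,8-dimethyl-2-(propan-2-yl)decahydronaphthalen-1-yl (2E)-3-(3-hydroxy-4-methoxyphenyl)prop-2-enoate | COc1ccc(/C=C/C(=O)O[C@H]2[C@@H]3[C@](C)(CCC[C@]3(C)O)CC[C@H]2C(C)C)cc1O | target

**Total steps:** 10. **Longest linear sequence:** 10 steps (1 to 19).

**Steps most likely to fail**

1. Step 4. Facial control may drop when a functionalised, γ-branched Grignard reagent is transferred, and the regio-defined enolate may be lost by proton transfer before the ring closes. The fallback sets out from 5 (as its Grignard reagent 7) and delivers methyl instead of the chain in the asymmetric step. Reagent 7 is added 1,2 to 3-ethoxycyclohex-2-en-1-one to give 3-ethoxy-1-[(3S)-3-(dimethoxymethyl)-4-methylpentyl]cyclohex-2-en-1-ol F1. Cold aqueous oxalic acid transposes it (Stork–Danheiser) with loss of ethanol to 3-[(3S)-3-(dimethoxymethyl)-4-methylpentyl]cyclohex-2-en-1-one F2. Asymmetric conjugate addition of Me3Al (Cu(O2C-2-thienyl), chiral phosphoramidite, Et2O, −30 °C) gives dimethylaluminium (3R)-3-[(3S)-3-(dimethoxymethyl)-4-methylpentyl]-3-methylcyclohex-1-en-1-olate F3, which TMSOTf silylates. The route is rejoined at silyl enol ether 9, which is closed to 11 as in step 4.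

2. Step 1. Enantiofacial discrimination may be insufficient with a secondary Grignard reagent on an acetal-bearing enoate, and 1,2-addition to the ester may compete. The fallback sets out from 2 and uses auxiliary control. Reagent 2 is added (CuBr·SMe2 cat., TMSCl, THF, −78 °C) to the purchasable chiral-pool acceptor (5R)-5-[(1R,2S,5R)-menthyloxy]furan-2(5H)-one, anti to the acetal substituent. This should give (4S,5R)-5-[(1R,2S,5R)-menthyloxy]-4-(propan-2-yl)oxolan-2-one F4 as a single crystallisable diastereomer. Acid-catalysed methanolysis (MeOH, HC(OMe)3, cat. H2SO4) opens the pseudo-ester with release of menthol, and the route is rejoined at 3.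

3. Step 6. Hydroboration of an alkene flanked by two fully substituted carbons may be sluggish or face-unselective, and hydride may be delivered from the alkoxyborane on the hydroxyl face. The fallback sets out from 12 and bypasses 13 and 14. Hydroxyl-directed epoxidation (VO(acac)2, t-BuOOH, CH2Cl2) on the face of the C4 hydroxyl group should give the 5β,6β-epoxy alcohol 5β,6β-epoxyeudesman-4β-ol F5. Trivalent titanium (Cp2TiCl from Cp2TiCl2 and Zn, 1,4-cyclohexadiene, THF) opens the oxirane homolytically at C5. The tertiary C5 radical should take a hydrogen atom on the α face, opposite the three axial β substituents, while the C6–O bond stays intact. The route is rejoined at diol 15.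

**Further compounds**
F1 | step 4 | 3-ethoxy-1-[(3S)-3-(dimethoxymethyl)-4-methylpentyl]cyclohex-2-en-1-ol | CCOC1=CC(O)(CC[C@H](C(OC)OC)C(C)C)CCC1
F2 | step 4 | 3-[(3S)-3-(dimethoxymethyl)-4-methylpentyl]cyclohex-2-en-1-one | O=C1C=C(CC[C@H](C(OC)OC)C(C)C)CCC1
F3 | step 4 | dimethylaluminium (3R)-3-[(3S)-3-(dimethoxymethyl)-4-methylpentyl]-3-methylcyclohex-1-en-1-olate | C[Al](C)OC1=C[C@@](C)(CC[C@H](C(OC)OC)C(C)C)CCC1
F4 | step 1 | (4S,5R)-5-[(1R,2S,5R)-menthyloxy]-4-(propan-2-yl)oxolan-2-one | O=C1C[C@@H](C(C)C)[C@H](O[C@@H]2C[C@H](C)CC[C@H]2C(C)C)O1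
F5 | step 6 | 5β,6β-epoxyeudesman-4β-ol | O1[C@H]2[C@]13[C@](C)(CCC[C@]3(C)O)CC[C@H]2C(C)C
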